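**Retrosynthetic overview**

1. Target 26 ⇐ ozonolysis of vinyl carbinol 25 ⇐ equatorial vinyl addition to 8-ketone 24 (sets C8) ⇐ 1,2-hydride shift of 8,9-epoxide 22 ⇐ sp2–sp3 Negishi union of vinyl iodide 17 (C9) with the zinc reagent of Z-iodo ester 19, whose geometry comes from the ring of lactone 18.
2. 17 ⇐ hydroxy ketone 15 ⇐ trans-decalin 11, made in the key step from monocyclic aldehyde 8 and acrolein: C1–C10 and C2–C3 form in one operation and close ring A onto a ready-made ring B.
3. Enabling feature: the C3 carbonyl carbon lies three bonds from C10 (C3–C4–C5–C10), C4 is quaternary (gem-dimethyl, so the aldehyde cannot enolise and closure is favoured), and C10 carries an exocyclic methylene (C20) on ring B. Hydrogen-atom transfer to C20 creates the tertiary C10 radical and the angular methyl at once, so a two-carbon acceptor (C1–C2) can be stitched between C10 and C3.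
4. 8 ⇐ cyclohexenone 1: a catalytic asymmetric Mukaiyama–Michael addition of ketene acetal 2 sets C5; the enol silane is methylenated at C10 through a phenylthiomethyl group and the C9 ketone is carried as a ketal.
5. Ring order: ring B is bought (1), ring A is formed in step 6; C3, C9 and C8 are then set by hydride delivery, epimerisation and Grignard addition, without protecting groups on oxygen after the ketal.

Key step: step 6

Numbering: ring and chain atoms carry the labdane numbers of the target (ring A = C1–C5, C10; ring B = C5–C10; C20 = methyl on C10; C17 = formyl carbon; C11–C16 = side chain).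
Assumption: the oxazaborolidinium catalyst derived from (S)-α,α-diphenylprolinol is taken to give the (1S)-adduct 3; if the facial sense is the reverse, the mirror-image catalyst is used and nothing else changes.

**Step 1**
Reactants: 1 cyclohex-2-en-1-one; 2 (1-methoxy-2-methylprop-1-enyloxy)trimethylsilane
Product: 3 methyl 2-methyl-2-[(1S)-3-(trimethylsilyloxy)cyclohex-2-en-1-yl]propanoate
Conditions: chiral oxazaborolidinium triflimide [from (S)-α,α-diphenylprolinol, o-tolylboroxine and Tf2NH] (20 mol %), toluene, −20 °C; non-aqueous work-up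
Reagents that add atoms: ketene silyl acetal 2, COC(O[Si](C)(C)C)=C(C)C
Why: Catalytic enantioselective Mukaiyama–Michael addition, a pairing of enone and ketene acetal of the type this catalyst class is known to handle; the catalyst-bound enone is attacked on one face to set C5, and silyl transfer leaves the enol silane regiodefined at C9=C10.

**Step 2**
Reactants: 3 methyl 2-methyl-2-[(1S)-3-(trimethylsilyloxy)cyclohex-2-en-1-yl]propanoate
Product: 4 methyl 2-methyl-2-[(1S,2R)-3-oxo-2-(phenylsulfanylmethyl)cyclohexyl]propanoate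
Conditions: PhSCH2Cl, TiCl4, CH2Cl2, −78 °C
Reagents that add atoms: chloromethyl phenyl sulfide, ClCSc1ccccc1
Why: Lewis-acid-mediated alkylation of a silyl enol ether by a thionium ion (Mukaiyama-type α-phenylthiomethylation) should be regiospecific at C10 and trans to the C5 substituent; the C10 centre is removed again in step 4.

**Step 3**
Reactants: 4 methyl 2-methyl-2-[(1S,2R)-3-oxo-2-(phenylsulfanylmethyl)cyclohexyl]propanoate
Product: 5 methyl 2-methyl-2-[(6R,7S)-6-(phenylsulfanylmethyl)-1,4-dioxaspiro[4.5]decan-7-yl]propanoate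
Conditions: TMSOCH2CH2OTMS, TMSOTf (5 mol %), CH2Cl2, −78 → −20 °C
Reagents that add atoms: 1,2-bis(trimethylsilyloxy)ethane, C[Si](C)(C)OCCO[Si](C)(C)C
Why: Aprotic silyl-transfer ketalisation should mask the C9 ketone without β-elimination of thiophenol, so that the later C10=C20 alkene is not conjugated to a carbonyl; no new stereocentre.

**Step 4**
Reactants: 5 methyl 2-methyl-2-[(6R,7S)-6-(phenylsulfanylmethyl)-1,4-dioxaspiro[4.5]decan-7-yl]propanoate
Product: 7 methyl 2-methyl-2-[(7S)-6-methylidene-1,4-dioxaspiro[4.5]decan-7-yl]propanoate, via sulfoxide 6 (not isolated)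
Conditions: mCPBA (1.0 equiv), NaHCO3, CH2Cl2, −78 °C; then CaCO3, toluene, 110 °C
Reagents that add atoms: none
Why: Sulfide oxidation followed by thermal syn-elimination of the sulfoxide; the only β-hydrogen is on C10, so the exocyclic C10=C20 methylene should be the sole alkene.

**Step 5**
Reactants: 7 methyl 2-methyl-2-[(7S)-6-methylidene-1,4-dioxaspiro[4.5]decan-7-yl]propanoate
Product: 8 2-methyl-2-[(7R)-6-methylidene-1,4-dioxaspiro[4.5]decan-7-yl]propanal (same spatial arrangement as 7; only the priorities change)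
Conditions: DIBAL-H (1.05 equiv), CH2Cl2, −78 °C
Reagents that add atoms: none
Why: Partial reduction of an ester; the aluminium hemiacetal of this hindered α-quaternary methyl ester should survive at −78 °C and release the aldehyde only on work-up.

**Step 6**
Reactants: 8 2-methyl-2-[(7R)-6-methylidene-1,4-dioxaspiro[4.5]decan-7-yl]propanal; 9 acrolein
Product: 11 (5R,10R)-9,9-(ethylenedioxy)-3-hydroxy-4,4,10-trimethyl-trans-decalin-2-carbaldehyde (mixture at C2 and C3), via iron enolate 10 (not isolated)
Conditions: Fe(acac)3 (30 mol %), PhSiH3 (2.5 equiv), acrolein (3 equiv), EtOH/ethylene glycol 5:1, 0 °C → rt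
Reagents that add atoms: acrolein 9, C=CC=O
Why: The iron hydride formed from Fe(acac)3 and PhSiH3 transfers a hydrogen atom to the C20 methylene of 8 to give the tertiary C10 radical, which adds to acrolein (Giese addition, C1–C10); the α-formyl radical is reduced by divalent iron to the iron enolate 10, whose C2 attacks the non-enolisable C3 aldehyde (C2–C3). The closest known reaction type is the iron-catalysed radical-polar crossover annulation of γ,δ-unsaturated aldehydes or ketones with enals and enones. Ring A closes by a 6-exo-trig (enolexo) aldol of the enolate carbon onto the aldehyde through a chair that the gem-dimethyl group at C4 favours. C10 is set in the intermolecular step: acrolein should approach the planar radical from the face opposite the bulky C5 substituent (equatorial attack, as with menthyl-type radicals), which places C1 trans to C4 and the new methyl axial, giving the trans-decalin. C2 and C3 arise without a need for control, since both are erased in step 7 and C3 is reset in step 8. The step needs hydrogen-atom transfer to the 1,1-disubstituted alkene in preference to carbonyl reduction, Giese addition faster than radical reduction, and aldol faster than enolate protonation; the unhindered acceptor in excess, the nucleophilic tertiary radical and the aldehyde held 1,6 to the enolate carbon should secure these.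

**Step 7**
Reactants: 11 (5R,10R)-9,9-(ethylenedioxy)-3-hydroxy-4,4,10-trimethyl-trans-decalin-2-carbaldehyde
Product: 13 (5R,10R)-9,9-(ethylenedioxy)-4,4,10-trimethyl-trans-decalin-3-one, via keto aldehyde 12 (not isolated)
Conditions: DMP, NaHCO3, CH2Cl2, 0 °C → rt; then K2CO3, MeOH, 40 °C
Reagents that add atoms: none
Why: Dess–Martin oxidation gives the 2-formyl ketone, and methoxide then removes the formyl group by retro-Claisen cleavage, which deletes the activating carbon and both uncontrolled centres.

**Step 8**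
Reactants: 13 (5R,10R)-9,9-(ethylenedioxy)-4,4,10-trimethyl-trans-decalin-3-one
Product: 15 (3R,5R,10R)-3-hydroxy-4,4,10-trimethyl-trans-decalin-9-one, via ketal alcohol 14 (not isolated)
Conditions: NaBH4, MeOH, 0 °C; then 2 M aq. HCl, THF, 40 °C
Reagents that add atoms: water, O
Why: Borohydride reduction with axial hydride delivery from the face opposite the axial methyls on C4 and C10 should give the equatorial 3-alcohol (cis to C20), as is usual for 4,4-dimethyl-3-ketones; aqueous acid then hydrolyses the ketal to free the C9 ketone.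

**Step 9**
Reactants: 15 (3R,5R,10R)-3-hydroxy-4,4,10-trimethyl-trans-decalin-9-one
Product: 17 (3R,5R,10R)-9-iodo-4,4,10-trimethyl-Δ8-octalin-3-ol, via hydrazone 16 (not isolated)
Conditions: N2H4·H2O, Et3N, EtOH, 80 °C; then I2, tetramethylguanidine, THF, 0 °C → rt
Reagents that add atoms: iodine, [I][I]
Why: Barton vinyl iodide synthesis; C9 has α-hydrogens only on C8, so the C8=C9 iodide is the only regioisomer, and the free hydroxyl is tolerated as with hindered ketones next to a quaternary carbon.

**Step 10**
Reactants: 18 4-methyl-5,6-dihydro-2H-pyran-2-one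
Product: 19 methyl (2Z)-5-iodo-3-methylpent-2-enoate
Conditions: TMSI, CH2Cl2, rt; then MeOH
Reagents that add atoms: iodotrimethylsilane, C[Si](C)(C)I; methanol, CO
Why: Silyl iodide cleavage of the lactone (iodide attacks the O–CH2 carbon by SN2) followed by methanolysis of the silyl ester; the Z geometry is inherited from the ring and no bond to the alkene is touched.

**Step 11**
Reactants: 17 (3R,5R,10R)-9-iodo-4,4,10-trimethyl-Δ8-octalin-3-ol; 19 methyl (2Z)-5-iodo-3-methylpent-2-enoate
Product: 21 methyl (3R,5S,10R,13Z)-3-hydroxy-17-norlabda-8,13-dien-15-oate, via zinc reagent 20 (not isolated)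
Conditions: 19, Zn dust, LiCl, THF, 40 °C; then 17, Pd(dppf)Cl2 (5 mol %), THF/DMA, 50 °C
Reagents that add atoms: iodo ester 19 (as zinc reagent 20), COC(=O)/C=C(/C)CCI
Why: Negishi sp2–sp3 cross-coupling; the alkylzinc iodide tolerates the ester and the free alcohol, and the alkene geometries of both partners are retained.

**Step 12**
Reactants: 21 methyl (3R,5S,10R,13Z)-3-hydroxy-17-norlabda-8,13-dien-15-oate
Product: 22 methyl (3R,5R,8S,9R,10R,13Z)-8,9-epoxy-3-hydroxy-17-norlabd-13-en-15-oate
Conditions: mCPBA (1.1 equiv), NaHCO3, CH2Cl2, 0 °C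
Reagents that add atoms: mCPBA, OOC(=O)c1cccc(Cl)c1
Why: Prilezhaev epoxidation; the electron-rich trisubstituted C8=C9 alkene should react in preference to the enoate, on the face anti to the axial C20 methyl, and either epoxide would converge in step 13.

**Step 13**
Reactants: 22 methyl (3R,5R,8S,9R,10R,13Z)-8,9-epoxy-3-hydroxy-17-norlabd-13-en-15-oate
Product: 24 methyl (3R,5S,9S,10R,13Z)-3-hydroxy-8-oxo-17-norlabd-13-en-15-oate, via 9-epi ketone 23 (not isolated)
Conditions: BF3·OEt2 (0.3 equiv), CH2Cl2, −78 → −40 °C; then DBU, CH2Cl2, rt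
Reagents that add atoms: none
Why: Meinwald rearrangement: the Lewis acid opens the epoxide at tertiary C9 and the antiperiplanar axial C8–H shifts to give the C8 ketone, first as the 9-epimer; DBU then equilibrates the enolisable C9 to the more stable equatorial side chain (9S).

**Step 14**
Reactants: 24 methyl (3R,5S,9S,10R,13Z)-3-hydroxy-8-oxo-17-norlabd-13-en-15-oate
Product: 25 methyl (3R,5S,8S,9S,10R,13Z)-8-ethenyl-3,8-dihydroxy-17-norlabd-13-en-15-oate
Conditions: CH2=CHMgBr (3.5 equiv), LaCl3·2LiCl (0.3 equiv), THF, −78 → −40 °C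
Reagents that add atoms: vinylmagnesium bromide, C=C[Mg]Br
Why: Grignard 1,2-addition; axial approach to C8 is blocked by the syn-axial C20 methyl, so the vinyl group should enter equatorially and leave the hydroxyl axial and cis to C20, while the lanthanum salt suppresses enolisation and the conjugated ester is inert at this temperature.

**Step 15**
Reactants: 25 methyl (3R,5S,8S,9S,10R,13Z)-8-ethenyl-3,8-dihydroxy-17-norlabd-13-en-15-oate
Product: 26 methyl (3R,5S,8R,9S,10R,13Z)-3,8-dihydroxy-17-oxolabd-13-en-15-oate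
Conditions: O3, CH2Cl2, pyridine, −78 °C (Sudan Red 7B end point); then Me2S
Reagents that add atoms: ozone, [O-][O+]=O
Why: Ozonolysis with reductive work-up; the monosubstituted vinyl group should be cleaved before the electron-poor trisubstituted enoate, giving the tertiary α-hydroxy aldehyde without touching a stereocentre.

**Compound list**

1 | cyclohex-2-en-1-one | O=C1C=CCCC1 | starting material
2 | (1-methoxy-2-methylprop-1-enyloxy)trimethylsilane | COC(O[Si](C)(C)C)=C(C)C | starting material
3 | methyl 2-methyl-2-[(1S)-3-(trimethylsilyloxy)cyclohex-2-en-1-yl]propanoate | COC(=O)C(C)(C)[C@H]1CCCC(O[Si](C)(C)C)=C1 | intermediate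
4 | methyl 2-methyl-2-[(1S,2R)-3-oxo-2-(phenylsulfanylmethyl)cyclohexyl]propanoate | COC(=O)C(C)(C)[C@H]1CCCC(=O)[C@@H]1CSc1ccccc1 | intermediate
5 | methyl 2-methyl-2-[(6R,7S)-6-(phenylsulfanylmethyl)-1,4-dioxaspiro[4.5]decan-7-yl]propanoate | COC(=O)C(C)(C)[C@H]1CCCC2(OCCO2)[C@@H]1CSc1ccccc1 | intermediate
6 | methyl 2-methyl-2-[(6R,7S)-6-(phenylsulfinylmethyl)-1,4-dioxaspiro[4.5]decan-7-yl]propanoate (sulfoxide epimers) | COC(=O)C(C)(C)[C@H]1CCCC2(OCCO2)[C@@H]1CS(=O)c1ccccc1 | intermediate
7 | methyl 2-methyl-2-[(7S)-6-methylidene-1,4-dioxaspiro[4.5]decan-7-yl]propanoate | COC(=O)C(C)(C)[C@H]1CCCC2(OCCO2)C1=C | intermediate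
8 | 2-methyl-2-[(7R)-6-methylidene-1,4-dioxaspiro[4.5]decan-7-yl]propanal | O=CC(C)(C)[C@H]1CCCC2(OCCO2)C1=C | intermediate
9 | acrolein (prop-2-enal) | C=CC=O | starting material
10 | iron enolate of 3-[(6R,7R)-6-methyl-7-(2-methyl-1-oxopropan-2-yl)-1,4-dioxaspiro[4.5]decan-6-yl]propanal (drawn as the enolate anion) | [O-]C=CC[C@@]1(C)C2(OCCO2)CCC[C@@H]1C(C)(C)C=O | intermediate
11 | (5R,10R)-9,9-(ethylenedioxy)-3-hydroxy-4,4,10-trimethyl-trans-decalin-2-carbaldehyde (C2 and C3 left undefined; both are erased in steps 7 and 8) | O=CC1C[C@@]2(C)C3(OCCO3)CCC[C@@H]2C(C)(C)C1O | intermediate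
12 | (5R,10R)-9,9-(ethylenedioxy)-4,4,10-trimethyl-3-oxo-trans-decalin-2-carbaldehyde (in equilibrium with its hydroxymethylene enol) | O=CC1C[C@@]2(C)C3(OCCO3)CCC[C@@H]2C(C)(C)C1=O | intermediate
13 | (5R,10R)-9,9-(ethylenedioxy)-4,4,10-trimethyl-trans-decalin-3-one | O=C1CC[C@@]2(C)C3(OCCO3)CCC[C@@H]2C1(C)C | intermediate
14 | (3R,5R,10R)-9,9-(ethylenedioxy)-4,4,10-trimethyl-trans-decalin-3-ol | O[C@@H]1CC[C@@]2(C)C3(OCCO3)CCC[C@@H]2C1(C)C | intermediate
15 | (3R,5R,10R)-3-hydroxy-4,4,10-trimethyl-trans-decalin-9-one | O[C@@H]1CC[C@@]2(C)C(=O)CCC[C@@H]2C1(C)C | intermediate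
16 | hydrazone of 15, (3R,5S,10R) | O[C@@H]1CC[C@@]2(C)C(=NN)CCC[C@@H]2C1(C)C | intermediate
17 | (3R,5R,10R)-9-iodo-4,4,10-trimethyl-Δ8-octalin-3-ol | O[C@@H]1CC[C@@]2(C)C(I)=CCC[C@@H]2C1(C)C | intermediate
18 | 4-methyl-5,6-dihydro-2H-pyran-2-one | CC1=CC(=O)OCC1 | starting material
19 | methyl (2Z)-5-iodo-3-methylpent-2-enoate | COC(=O)/C=C(/C)CCI | intermediate
20 | [(3Z)-5-methoxy-3-methyl-5-oxopent-3-en-1-yl]zinc iodide | COC(=O)/C=C(/C)CC[Zn]I | intermediate
21 | methyl (3R,5S,10R,13Z)-3-hydroxy-17-norlabda-8,13-dien-15-oate | COC(=O)/C=C(/C)CCC1=CCC[C@@H]2C(C)(C)[C@H](O)CC[C@@]12C | intermediate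
22 | methyl (3R,5R,8S,9R,10R,13Z)-8,9-epoxy-3-hydroxy-17-norlabd-13-en-15-oate | COC(=O)/C=C(/C)CC[C@]12O[C@H]1CC[C@@H]3C(C)(C)[C@H](O)CC[C@@]23C | intermediate
23 | methyl (3R,5S,9R,10R,13Z)-3-hydroxy-8-oxo-17-norlabd-13-en-15-oate (9-epimer) | COC(=O)/C=C(/C)CC[C@@H]1[C@]2(C)CC[C@@H](O)C(C)(C)[C@H]2CCC1=O | intermediate
24 | methyl (3R,5S,9S,10R,13Z)-3-hydroxy-8-oxo-17-norlabd-13-en-15-oate | COC(=O)/C=C(/C)CC[C@H]1[C@]2(C)CC[C@@H](O)C(C)(C)[C@H]2CCC1=O | intermediate
25 | methyl (3R,5S,8S,9S,10R,13Z)-8-ethenyl-3,8-dihydroxy-17-norlabd-13-en-15-oate | COC(=O)/C=C(/C)CC[C@H]1[C@]2(C)CC[C@@H](O)C(C)(C)[C@H]2CC[C@]1(O)C=C | intermediate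
26 | methyl (3R,5S,8R,9S,10R,13Z)-3,8-dihydroxy-17-oxolabd-13-en-15-oate | COC(=O)/C=C(/C)CC[C@H]1[C@]2(C)CC[C@@H](O)C(C)(C)[C@H]2CC[C@]1(O)C=O | target

**Step count and risks**

Total step count: 15. Longest linear sequence: 14 (steps 1–9 and 11–15; step 10 is the side branch).

Steps most likely to fail:

- **Step 6.** The intermolecular radical addition may show poor facial selectivity at C10 (some cis-fused product), or the iron enolate may be protonated before it closes onto the aldehyde.

- **Step 13.** The cationic epoxide opening may divert into migration of the C20 methyl or ring contraction instead of the 1,2-hydride shift, or the C9 equilibration may stop short. The fallback avoids cations and sets out from epoxide 22. Silylation (TBSOTf, 2,6-lutidine) would give the silyl ether F1. Cp2TiCl (trivalent titanium, made from Cp2TiCl2 and Mn dust) with 1,4-cyclohexadiene would open the epoxide homolytically at C9, and the tertiary radical would take up a hydrogen atom to give the 8-alcohol F2. Dess–Martin oxidation would give the silylated ketone F3 (C9 can be equilibrated with DBU at this stage), and HF·pyridine would return to the route at ketone 24.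

- **Step 15.** Ozone may also attack the trisubstituted enoate, or the α-hydroxy aldehyde may be oxidised further. The fallback brings in C17 as a masked hydroxymethyl group and sets out from ketone 24. (Isopropoxydimethylsilyl)methylmagnesium chloride would add equatorially to give the silane F4. Tamao–Fleming oxidation (KF, KHCO3, H2O2, THF/MeOH) would give the triol F5. TEMPO/PhI(OAc)2 would then oxidise only the primary alcohol and arrive at target 26.

**Further compounds**

F1 | step 13 | methyl (3R,5R,8S,9R,10R,13Z)-3-(tert-butyldimethylsilyloxy)-8,9-epoxy-17-norlabd-13-en-15-oate | COC(=O)/C=C(/C)CC[C@]12O[C@H]1CC[C@@H]3C(C)(C)[C@H](O[Si](C)(C)C(C)(C)C)CC[C@@]23C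
F2 | step 13 | methyl (3R,5S,8S,9S,10R,13Z)-3-(tert-butyldimethylsilyloxy)-8-hydroxy-17-norlabd-13-en-15-oate | COC(=O)/C=C(/C)CC[C@H]1[C@]2(C)CC[C@@H](O[Si](C)(C)C(C)(C)C)C(C)(C)[C@H]2CC[C@@H]1O
F3 | step 13 | methyl (3R,5S,9S,10R,13Z)-3-(tert-butyldimethylsilyloxy)-8-oxo-17-norlabd-13-en-15-oate | COC(=O)/C=C(/C)CC[C@H]1[C@]2(C)CC[C@@H](O[Si](C)(C)C(C)(C)C)C(C)(C)[C@H]2CCC1=O
F4 | step 15 | methyl (3R,5S,8R,9S,10R,13Z)-3,8-dihydroxy-17-(isopropoxydimethylsilyl)labd-13-en-15-oate | COC(=O)/C=C(/C)CC[C@H]1[C@]2(C)CC[C@@H](O)C(C)(C)[C@H]2CC[C@]1(O)C[Si](C)(C)OC(C)C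
F5 | step 15 | methyl (3R,5S,8R,9S,10R,13Z)-3,8,17-trihydroxylabd-13-en-15-oate | COC(=O)/C=C(/C)CC[C@H]1[C@]2(C)CC[C@@H](O)C(C)(C)[C@H]2CC[C@]1(O)CO
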